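The readings are simulated with made-up constants; scatter was added.

The ratio of Z left to Q at the top of the Q curve gives the selectivity factor s, as long as Z and Q are lost to one reagent: Q is then lost s times as fast as Z per unit of concentration, so Q stops rising where Z over Q equals s.

- time up to 12 d at which Q stands highest
- the amount of Q, in percent of the Z charged, at that time

| setting | delta | flask |
|---|---|---|
| Z | 16 mM | 16 mM |
| E | 19.2 mM | 19.2 mM |
| remark | the very flask that is asked about, followed so far |  |
| time |  | 12 d |
| volume of the second phase over the first |  | 1.0 |

delta run (percent of the Z charged)

| time / d | Q / % | Z / % |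
|---|---|---|
| 0.125 | 9.1 | 89.0 |
| 0.417 | 17.0 | 62.6 |
| 1.67 | 14.1 | 37.1 |
| 6.00 | 10.2 | 30.8 |

(scatter of a reading: 0.3 percentage points)

- in the second phase: E; everything else is in the first
- charges count per volume of the first phase; a concentration in a rate is the amount of a species over the volume of its own phase; every rate counts per litre of the first phase
- the earlier runs hold the two phases in the same ratio of volumes as the flask asked about

Reckoned on z, the fraction of Z left, with q the fraction standing as Q, the clock drops out so long as Z and Q are lost to one reagent:

q = (z − z^s)/(s − 1)

z at the top = s^(−1/(s − 1)), and q at the top = z/s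

The reading at 0.417 d is taken as the top, so s = 3.68. This s gives 8.91% at the first reading, which shows 9.1%. The curve tops at z = 61.5% and q = 16.7%, 0.3 percentage points under that reading, about its scatter.

If each Z gone takes one E, and each Q reacting on takes a second, then:

E used per Z charged = 2(1 − z) − q

At the last reading this count is 1.28, more than the 1.20 charged, so the count does not hold that late in the delta run. At the top it is 0.603, the E bill of the peak: the E needed per Z charged to reach the top.

Now the settings, by hand. Time: the first two readings put the top near 0.429 d, far inside the limit. E: the charge exceeds the bill, so the flask can reach the top. Z: more Z on the same E lowers E per Z, and below the bill Q should stop short of the top.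

The forecast stands later and higher, at 0.45 d and 17.2%: “Afterwards Q only declines”.

The flask gives 0.460 d and 17.2%.

    Z + Q → J (k = 0.530 /M/h)
    L ⇌ E, rate k2*([L] - [E]/K2) per volume of the first phase (partition coefficient = 1.30, kL = 0.210 /h)
    Z + L → Q (k = 15.0 /M/h)
    Q ⇌ D (K = 0.150, k = 0.0190 /h)
    L + Q → X (k = 47.0 /M/h)
    L → G (k = 0.0280 /h)

At that time the flask holds E at 33.6% of its charge, L at 2.38 mM and G at 0.935 mM. So 0.589 of E per Z charged has reacted with Z and Q, against the bill of 0.603. The neighbour flask, charged with 64 mM of Z, has 0.300 of E per Z, half the bill. Its Q tops at 10.4%, below 16.7%. At 12.0 d the neighbour flask holds E at 0%, L at 0 mM and Z at 60.3%.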